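Amounts here are booked in percent of the substrate charged, the limiting reagent, under four entries: intermediate, target, substrate not yet turned, and an unaccounted remainder.

| flask | substrate | free catalyst | remark | time |
|---|---|---|---|---|
| gamma | 0.25 M | 8.8 mM | run made earlier |  |
| alpha | 0.12 M | 8.8 mM | run made earlier |  |
| zeta | 0.50 M | 8.8 mM | run made earlier |  |
| elm | 0.25 M | 8.8 mM | a closed flask charged with all of it at once and left for 1.0 h | 1.0 h |
| ash | 0.25 M | 8.8 mM | a single well-mixed tank run continuously and read at steady state, 1.0 h in it on average |  |
| oak | 0.25 M | 8.8 mM | plug flow through a tube for 1.0 h, no back-mixing | 1.0 h |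
| larch | 0.25 M (fed, over 0.800 h) | 8.8 mM | all but substrate at the start; substrate goes in evenly over 0.800 h, the run ends at 1.0 h | 1.0 h |

| run | time / min | intermediate / % | target / % |
|---|---|---|---|
| gamma | 15.0 | 79.5 | 4.1 |
| gamma | 30.0 | 82.5 | 7.8 |
| gamma | 50.0 | 78.5 | 11.2 |
| gamma | 60.0 | 77.0 | 12.2 |
| alpha | 4.00 | 44.5 | 1.4 |
| alpha | 8.00 | 66.0 | 1.5 |
| alpha | 20.0 | 81.2 | 4.8 |
| alpha | 50.0 | 79.2 | 11.5 |
| zeta | 4.00 | 44.4 | 1.0 |
| zeta | 8.00 | 66.0 | 1.9 |
| zeta | 20.0 | 82.0 | 5.0 |
| zeta | 50.0 | 79.2 | 11.2 |

(scatter of a reading: 0.5 percentage points)

- the stated concentrations are those of everything mixed, before any reaction; amounts are the same in each set-up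
- the feed brings no volume worth counting
- the earlier runs were made in a closed, stirred flask

- the set-up with the highest amount of intermediate at the outlet or at the end, in percent of the substrate put in ("none" if the first two lie within 2 percentage points) (elm / ash / oak / larch / none)
- amount of intermediate at the outlet or at the end, in percent of the substrate put in, elm
- amount of intermediate at the outlet or at the end, in percent of the substrate put in, ash
- amount of intermediate at the outlet or at the end, in percent of the substrate put in, oak
- amount of intermediate at the outlet or at the end, in percent of the substrate put in, larch

At 50.0 min the three earlier runs, from 0.12 M to 0.50 M of substrate, read alike within the scatter, so one ledger serves them. Their mean leaves a remainder of 9.73 % outside intermediate and target. The alpha reading at 8.00 min gives unturned substrate a mean life of 5.81 min.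

The target entry replaces a bending curve by its mean. Gamma's intermediate averages 79.4 % over its readings, which gives the mean drain 0.154 /h, the target formed per hour as a share of the intermediate present.

Elm and oak share gamma's history, so their books close at 78.1 % intermediate. In larch, substrate arriving evenly spends on average 0.600 h in the flask, so target is booked at 8.32 %. Substrate still unturned at the end is booked at 1.53 %, which closes larch at 80.4 % intermediate. The tank ash, with the same entries and a mean stay of 1.0 h, closes at 71.3 %. This reckoning therefore puts larch 2.3 percentage points above elm, past the margin of 2 points.

The forecast differs on ash, on larch and on the best. It gives 77.8 % for elm and oak, 65 % for ash and 71 % for larch, where “late substrate meets weakened catalyst”, and its best is none.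

The flask gives 77.3 % for elm and oak, 69.8 % for ash and 82.9 % for larch, so the best is larch.

    substrate → intermediate (k = 0.00261 /s)
    2 free catalyst → spent catalyst (k = 0.0571 /M/s)
    free catalyst + intermediate → free catalyst + target (k = 0.0139 /M/s)
    substrate → uncatalysed product (k = 2.87 × 10⁻⁴ /s)

The first half-life of free catalyst at its charged amount, by the pairing into spent catalyst alone, 0.276 h, is shorter than the 0.400 h at which larch's substrate arrives on average. Larch ends with 5.87 % target, below the 8.32 % booked from gamma's mean drain of 0.154 /h. The neighbour flask like elm, with a quarter of the free catalyst, ends at 5.97 % target on 84.1 % intermediate, a drain of 0.0710 /h reckoned on its final intermediate, half of gamma's.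

(The readings are calculated with made-up constants; noise was put on by code.)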